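## Retrosynthetic overview

1. The side chain is numbered from the benzylic carbon C1 to the methyl C17 (carbinol C16, alkenes C8=C9 and C11=C12). The strategy rests on the heptamethylene run C1–C7 between the resorcinol ring and the skipped diene: it carries no heteroatom and so no polar handle, and its C2–C3 bond is cut as the union of two primary alkyl radicals, each released from a carboxylic acid.
2. This gives a 3-(3,5-dioxygenated phenyl)propanoic acid and (7Z,10Z,15S)-15-silyloxyhexadeca-7,10-dienoic acid, joined as their N-hydroxyphthalimide esters by nickel-electrocatalytic doubly decarboxylative coupling.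
3. The dienoic acid comes from CuI-mediated coupling of methyl oct-7-ynoate with a propargylic bromide to the 7,10-diyne, then cis-semihydrogenation. The (S)-carbinol comes from (S)-propylene oxide opened by a silylbutynyl Grignard reagent.
4. No ring is formed at any stage; the benzene ring is bought. The phenols travel as methoxymethyl ethers so that one acidic methanolysis frees all three hydroxyls.

Key step: step 14

Remark: the resorcinol oxygens are masked as methoxymethyl rather than methyl ethers, because thiolate demethylation of a 5-alkylresorcinol dimethyl ether tends to halt at the monomethyl ether and boron halides endanger the skipped diene. The methyl ethers are therefore removed from the simple saturated acid before the coupling.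

## Route

Step 1
Reactants: 1 oct-7-ynoic acid
Product: 2 methyl oct-7-ynoate
Conditions: MeOH, H2SO4 (cat.), reflux
Reagents that add atoms: methanol, CO
Why: Fischer esterification masks the acid so that its carboxylate cannot be O-propargylated in step 7, and the terminal alkyne is inert to acidic methanol.

Step 2
Reactants: 3 (4-bromobut-1-yn-1-yl)trimethylsilane; 4 (S)-propylene oxide
Product: 6 (S)-7-(trimethylsilyl)hept-6-yn-2-ol, via Grignard reagent 5 (not isolated)
Conditions: Mg, I2 (cat.), THF, 40 °C; then CuI (10 mol %), 4, THF, −30 °C → 0 °C; aq. NH4Cl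
Reagents that add atoms: none
Why: Copper-catalysed Grignard opening of a terminal epoxide occurs at the unsubstituted CH2, so the C–O bond of the stereocenter is never broken and the (S) configuration of 4 passes unchanged into the carbinol.

Step 3
Reactants: 6 (S)-7-(trimethylsilyl)hept-6-yn-2-ol
Product: 7 (S)-tert-butyldimethyl{[7-(trimethylsilyl)hept-6-yn-2-yl]oxy}silane
Conditions: TBSCl, imidazole, DMF, rt
Reagents that add atoms: tert-butyldimethylsilyl chloride, CC(C)(C)[Si](C)(C)Cl
Why: Imidazole-promoted silylation of a secondary alcohol gives an ether that withstands the base, organolithium, copper and hydrogenation steps ahead.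

Step 4
Reactants: 7 (S)-tert-butyldimethyl{[7-(trimethylsilyl)hept-6-yn-2-yl]oxy}silane
Product: 8 (S)-tert-butyl(hept-6-yn-2-yloxy)dimethylsilane
Conditions: K2CO3, MeOH, rt
Reagents that add atoms: none
Why: Methoxide-mediated protodesilylation cleaves the C(sp)–Si bond selectively, since an acetylide leaves silicon readily while the hindered O-silyl ether is untouched.

Step 5
Reactants: 8 (S)-tert-butyl(hept-6-yn-2-yloxy)dimethylsilane
Product: 10 (S)-7-[(tert-butyldimethylsilyl)oxy]oct-2-yn-1-ol, via lithium acetylide 9 (not isolated)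
Conditions: n-BuLi, THF, −78 → 0 °C; (CH2O)n, 0 °C → rt; aq. NH4Cl
Reagents that add atoms: formaldehyde (as paraformaldehyde), C=O
Why: Deprotonation of the terminal alkyne and addition of the lithium acetylide to formaldehyde (hydroxymethylation) is the standard route to a primary propargylic alcohol.

Step 6
Reactants: 10 (S)-7-[(tert-butyldimethylsilyl)oxy]oct-2-yn-1-ol
Product: 11 (S)-[(8-bromooct-6-yn-2-yl)oxy](tert-butyl)dimethylsilane
Conditions: CBr4, PPh3, CH2Cl2, 0 °C
Reagents that add atoms: carbon tetrabromide, BrC(Br)(Br)Br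
Why: Appel bromination converts the primary propargylic alcohol into the bromide under neutral conditions that leave the silyl ether intact.

Step 7
Reactants: 2 methyl oct-7-ynoate; 11 (S)-[(8-bromooct-6-yn-2-yl)oxy](tert-butyl)dimethylsilane
Product: 13 methyl (S)-15-[(tert-butyldimethylsilyl)oxy]hexadeca-7,10-diynoate, via copper acetylide 12 (not isolated)
Conditions: CuI (1 equiv), NaI (1 equiv), Cs2CO3 (1 equiv), DMF, rt
Reagents that add atoms: none
Why: The monovalent copper acetylide formed from 2 under mild carbonate base displaces the propargylic halide (activated as the iodide by NaI) at its CH2 carbon, the established copper-mediated alkyne–propargyl halide coupling to 1,4-diynes, and the ester is tolerated.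

Step 8
Reactants: 13 methyl (S)-15-[(tert-butyldimethylsilyl)oxy]hexadeca-7,10-diynoate
Product: 14 methyl (7Z,10Z,15S)-15-[(tert-butyldimethylsilyl)oxy]hexadeca-7,10-dienoate
Conditions: Ni(OAc)2·4H2O, NaBH4, H2NCH2CH2NH2, H2 (1 atm), EtOH, rt
Reagents that add atoms: none
Why: Brown semihydrogenation delivers hydrogen syn from the ethylenediamine-poisoned nickel boride surface, so both alkynes should become Z-alkenes, and the amine-deactivated catalyst reduces alkenes far more slowly than alkynes.

Step 9
Reactants: 14 methyl (7Z,10Z,15S)-15-[(tert-butyldimethylsilyl)oxy]hexadeca-7,10-dienoate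
Product: 15 (7Z,10Z,15S)-15-[(tert-butyldimethylsilyl)oxy]hexadeca-7,10-dienoic acid
Conditions: LiOH·H2O, THF/MeOH/H2O, rt; then 1 M HCl to pH 4, 0 °C
Reagents that add atoms: lithium hydroxide (hydroxide oxygen), [Li+].[OH-]
Why: Saponification of an unhindered methyl ester at room temperature uses a base too weak to move the skipped diene into conjugation, and the secondary silyl ether is stable to it.

Step 10
Reactants: 15 (7Z,10Z,15S)-15-[(tert-butyldimethylsilyl)oxy]hexadeca-7,10-dienoic acid
Product: 16 1,3-dioxoisoindolin-2-yl (7Z,10Z,15S)-15-[(tert-butyldimethylsilyl)oxy]hexadeca-7,10-dienoate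
Conditions: N-hydroxyphthalimide, DIC, DMAP (10 mol %), CH2Cl2, rt
Reagents that add atoms: N-hydroxyphthalimide, O=C1c2ccccc2C(=O)N1O
Why: Steglich-type carbodiimide acylation of N-hydroxyphthalimide gives the redox-active ester under neutral conditions.

Step 11
Reactants: 17 3-(3,5-dimethoxyphenyl)propanoic acid
Product: 18 3-(3,5-dihydroxyphenyl)propanoic acid
Conditions: 48% aq. HBr, AcOH, reflux
Reagents that add atoms: none
Why: Acid-mediated aryl methyl ether cleavage (bromide attack on the protonated ether) can be driven to completion on this robust saturated acid, which carries no alkene or silyl group.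

Step 12
Reactants: 18 3-(3,5-dihydroxyphenyl)propanoic acid
Product: 20 3-[3,5-bis(methoxymethoxy)phenyl]propanoic acid, via methoxymethyl ester 19 (not isolated)
Conditions: MOMCl, i-Pr2NEt, DMF, 0 °C → rt; then aq. LiOH, MeOH, rt; 1 M HCl to pH 4, 0 °C
Reagents that add atoms: chloromethyl methyl ether, COCCl; lithium hydroxide (hydroxide oxygen), [Li+].[OH-]
Why: O-Alkylation of both phenols and the carboxylate with chloromethyl methyl ether, then saponification of the labile methoxymethyl ester in the same flask, leaves the base-stable aryl acetal ethers.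

Step 13
Reactants: 20 3-[3,5-bis(methoxymethoxy)phenyl]propanoic acid
Product: 21 1,3-dioxoisoindolin-2-yl 3-[3,5-bis(methoxymethoxy)phenyl]propanoate
Conditions: N-hydroxyphthalimide, DIC, DMAP (10 mol %), CH2Cl2, rt
Reagents that add atoms: N-hydroxyphthalimide, O=C1c2ccccc2C(=O)N1O
Why: Steglich-type carbodiimide esterification as in step 10, to which the acetal ethers are inert.

Step 14
Reactants: 16 1,3-dioxoisoindolin-2-yl (7Z,10Z,15S)-15-[(tert-butyldimethylsilyl)oxy]hexadeca-7,10-dienoate (1 equiv); 21 1,3-dioxoisoindolin-2-yl 3-[3,5-bis(methoxymethoxy)phenyl]propanoate (3 equiv)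
Product: 22 tert-butyl({(2S,6Z,9Z)-17-[3,5-bis(methoxymethoxy)phenyl]heptadeca-6,9-dien-2-yl}oxy)dimethylsilane
Conditions: NiCl2(MeOCH2CH2OMe) (20 mol %), 2,2′:6′,2″-terpyridine (20 mol %), NaI, DMF, Zn anode, reticulated vitreous carbon cathode, undivided cell, constant current, rt, argon
Reagents that add atoms: none
Why: Cathodic reduction turns the divalent nickel–terpyridine complex into low-valent nickel, which transfers one electron to each N-acyloxyphthalimide; N–O scission and loss of CO2 release the primary radicals at C3 (from 16) and C2 (from 21), nickel captures them in turn, and reductive elimination from a dialkyl trivalent nickel species forms the C2–C3 bond. The closest known reaction type is the nickel-electrocatalytic doubly decarboxylative C(sp3)–C(sp3) cross-coupling of two redox-active esters, the reductive counterpart of a mixed Kolbe electrolysis. No ring closes and no stereocenter is created, and the C16 silyloxy centre is remote from both radical sites and is not touched. The step needs cross-coupling over homocoupling, which two primary esters do not bias, so the inexpensive 21 is used in threefold excess and its dimer, like that of 16, should differ enough in polarity from 22 to be removed on silica. Working at the cathode keeps the electron-rich resorcinol diether away from oxidation, which an anodic Kolbe coupling would not. The C3 radical is a hept-6-enyl radical whose 6-exo closure onto C8 and 1,5-hydrogen shift from allylic C7 are both slow against capture by nickel, so the Z,Z-diene should stay intact.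

Step 15
Reactants: 22 tert-butyl({(2S,6Z,9Z)-17-[3,5-bis(methoxymethoxy)phenyl]heptadeca-6,9-dien-2-yl}oxy)dimethylsilane
Product: 23 Hansfordiol D, 5-[(8Z,11Z,16S)-16-hydroxyheptadeca-8,11-dien-1-yl]benzene-1,3-diol
Conditions: HCl (2 M in MeOH), 45 °C, argon
Reagents that add atoms: none
Why: Acid-catalysed acetal exchange passes both methoxymethyl groups to methanol as dimethoxymethane and solvolyses the silyl ether in the same operation, and skipped Z,Z-dienes tolerate methanolic HCl as in the routine methanolysis of polyunsaturated lipids.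

## Compound list

1 | oct-7-ynoic acid | C#CCCCCCC(=O)O | starting material
2 | methyl oct-7-ynoate | C#CCCCCCC(=O)OC | intermediate
3 | (4-bromobut-1-yn-1-yl)trimethylsilane | C[Si](C)(C)C#CCCBr | starting material
4 | (S)-propylene oxide, (S)-2-methyloxirane | C[C@H]1CO1 | starting material
5 | [4-(trimethylsilyl)but-3-yn-1-yl]magnesium bromide | C[Si](C)(C)C#CCC[Mg]Br | intermediate (not isolated)
6 | (S)-7-(trimethylsilyl)hept-6-yn-2-ol | C[C@H](O)CCCC#C[Si](C)(C)C | intermediate
7 | (S)-tert-butyldimethyl{[7-(trimethylsilyl)hept-6-yn-2-yl]oxy}silane | C[C@H](O[Si](C)(C)C(C)(C)C)CCCC#C[Si](C)(C)C | intermediate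
8 | (S)-tert-butyl(hept-6-yn-2-yloxy)dimethylsilane | C[C@H](O[Si](C)(C)C(C)(C)C)CCCC#C | intermediate
9 | lithium (S)-6-[(tert-butyldimethylsilyl)oxy]hept-1-yn-1-ide | C[C@H](O[Si](C)(C)C(C)(C)C)CCCC#C[Li] | intermediate (not isolated)
10 | (S)-7-[(tert-butyldimethylsilyl)oxy]oct-2-yn-1-ol | C[C@H](O[Si](C)(C)C(C)(C)C)CCCC#CCO | intermediate
11 | (S)-[(8-bromooct-6-yn-2-yl)oxy](tert-butyl)dimethylsilane | C[C@H](O[Si](C)(C)C(C)(C)C)CCCC#CCBr | intermediate
12 | (8-methoxy-8-oxooct-1-yn-1-yl)copper, the monovalent copper acetylide of 2 | COC(=O)CCCCCC#C[Cu] | intermediate (not isolated)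
13 | methyl (S)-15-[(tert-butyldimethylsilyl)oxy]hexadeca-7,10-diynoate | C[C@H](O[Si](C)(C)C(C)(C)C)CCCC#CCC#CCCCCCC(=O)OC | intermediate
14 | methyl (7Z,10Z,15S)-15-[(tert-butyldimethylsilyl)oxy]hexadeca-7,10-dienoate | C[C@H](O[Si](C)(C)C(C)(C)C)CCC/C=C\C/C=C\CCCCCC(=O)OC | intermediate
15 | (7Z,10Z,15S)-15-[(tert-butyldimethylsilyl)oxy]hexadeca-7,10-dienoic acid | C[C@H](O[Si](C)(C)C(C)(C)C)CCC/C=C\C/C=C\CCCCCC(=O)O | intermediate
16 | 1,3-dioxoisoindolin-2-yl (7Z,10Z,15S)-15-[(tert-butyldimethylsilyl)oxy]hexadeca-7,10-dienoate | C[C@H](O[Si](C)(C)C(C)(C)C)CCC/C=C\C/C=C\CCCCCC(=O)ON1C(=O)c2ccccc2C1=O | intermediate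
17 | 3-(3,5-dimethoxyphenyl)propanoic acid | COc1cc(CCC(=O)O)cc(OC)c1 | starting material
18 | 3-(3,5-dihydroxyphenyl)propanoic acid | OC(=O)CCc1cc(O)cc(O)c1 | intermediate
19 | methoxymethyl 3-[3,5-bis(methoxymethoxy)phenyl]propanoate | COCOC(=O)CCc1cc(OCOC)cc(OCOC)c1 | intermediate (not isolated)
20 | 3-[3,5-bis(methoxymethoxy)phenyl]propanoic acid | COCOc1cc(CCC(=O)O)cc(OCOC)c1 | intermediate
21 | 1,3-dioxoisoindolin-2-yl 3-[3,5-bis(methoxymethoxy)phenyl]propanoate | COCOc1cc(CCC(=O)ON2C(=O)c3ccccc3C2=O)cc(OCOC)c1 | intermediate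
22 | tert-butyl({(2S,6Z,9Z)-17-[3,5-bis(methoxymethoxy)phenyl]heptadeca-6,9-dien-2-yl}oxy)dimethylsilane | C[C@H](O[Si](C)(C)C(C)(C)C)CCC/C=C\C/C=C\CCCCCCCc1cc(OCOC)cc(OCOC)c1 | intermediate
23 | Hansfordiol D, 5-[(8Z,11Z,16S)-16-hydroxyheptadeca-8,11-dien-1-yl]benzene-1,3-diol | C[C@H](O)CCC/C=C\C/C=C\CCCCCCCc1cc(O)cc(O)c1 | target

## Step count and risk

Total step count: 15. Longest linear sequence: 11 steps (steps 2 to 10, then 14 and 15).

Steps most likely to fail:

1. Step 14. The two primary esters may pair statistically, so that homocoupling uses up 16. The esters may also be reduced or hydrolysed before nickel captures the radicals, or the C3 radical may cyclise or shift a hydrogen and scramble the diene. The fallback gives up the radical union and forms the aryl–C1 bond by B-alkyl Suzuki–Miyaura coupling. It sets out from 14 and comes back at 22. Reduction of 14 with i-Bu2AlH in CH2Cl2 at −78 °C should give (7Z,10Z,15S)-15-[(tert-butyldimethylsilyl)oxy]hexadeca-7,10-dienal F1. Wittig methylenation with Ph3P=CH2 (from Ph3PCH3Br and KOt-Bu, THF, 0 °C) should give tert-butyl{[(2S,6Z,9Z)-heptadeca-6,9,16-trien-2-yl]oxy}dimethylsilane F2. 9-Borabicyclo[3.3.1]nonane in THF hydroborates only the monosubstituted alkene and should give 9-{(8Z,11Z,16S)-16-[(tert-butyldimethylsilyl)oxy]heptadeca-8,11-dien-1-yl}-9-borabicyclo[3.3.1]nonane F3. This is coupled without isolation (PdCl2(dppf), aq. K3PO4, THF/DMF, 60 °C) with 1-bromo-3,5-bis(methoxymethoxy)benzene F4, made from commercial 5-bromobenzene-1,3-diol with MOMCl and i-Pr2NEt. The product is 22.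

2. Step 8. Hydrogen uptake across two alkynes may run on to monoenes or stall at ene-ynes, and Z-to-E drift may occur, giving mixtures that are hard to separate. The fallback replaces catalytic hydrogenation by stoichiometric hydroboration and protonolysis. It sets out from 13 and comes back at 14. Dicyclohexylborane (from BH3·SMe2 and cyclohexene, 2.2 equiv, THF, 0 °C) adds syn to each alkyne and should give methyl (15S)-15-[(tert-butyldimethylsilyl)oxy]-8,11-bis(dicyclohexylboranyl)hexadeca-7,10-dienoate F5, in which the position of boron on each alkene does not matter. Protonolysis of the two alkenyl C–B bonds with AcOH at rt proceeds with retention and should give 14, with no path to over-reduction.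

3. Step 7. The acetylide may attack the propargylic halide at the remote alkyne carbon and give an allenyne, the carbonate base may isomerise the 1,4-diyne to allenes, and the alkyne may homocouple oxidatively. The fallback builds the C7=C8 alkene of 14 by a Z-selective Wittig reaction and never forms the 1,4-diyne. It sets out from 8 and comes back at 14. Lithium acetylide 9 with ethylene oxide and BF3·OEt2 (THF, −78 °C) should give (S)-8-[(tert-butyldimethylsilyl)oxy]non-3-yn-1-ol F6. Semihydrogenation of this single alkyne (H2, Pd/CaCO3 poisoned with Pb(OAc)2, quinoline) should give (S,Z)-8-[(tert-butyldimethylsilyl)oxy]non-3-en-1-ol F7. I2, PPh3 and imidazole should give (S,Z)-tert-butyl[(9-iodonon-6-en-2-yl)oxy]dimethylsilane F8, and PPh3 in MeCN at 80 °C should give [(3Z,8S)-8-[(tert-butyldimethylsilyl)oxy]non-3-en-1-yl]triphenylphosphonium iodide F9. The ylide from F9 (NaN(SiMe3)2, THF, −78 °C) and commercial methyl 7-oxoheptanoate should give 14.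

## Further compounds

F1 | step 14 | (7Z,10Z,15S)-15-[(tert-butyldimethylsilyl)oxy]hexadeca-7,10-dienal | C[C@H](O[Si](C)(C)C(C)(C)C)CCC/C=C\C/C=C\CCCCCC=O
F2 | step 14 | tert-butyl{[(2S,6Z,9Z)-heptadeca-6,9,16-trien-2-yl]oxy}dimethylsilane | C[C@H](O[Si](C)(C)C(C)(C)C)CCC/C=C\C/C=C\CCCCCC=C
F3 | step 14 | 9-{(8Z,11Z,16S)-16-[(tert-butyldimethylsilyl)oxy]heptadeca-8,11-dien-1-yl}-9-borabicyclo[3.3.1]nonane | C[C@H](O[Si](C)(C)C(C)(C)C)CCC/C=C\C/C=C\CCCCCCCB1C2CCCC1CCC2
F4 | step 14 | 1-bromo-3,5-bis(methoxymethoxy)benzene | COCOc1cc(Br)cc(OCOC)c1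
F5 | step 8 | methyl (15S)-15-[(tert-butyldimethylsilyl)oxy]-8,11-bis(dicyclohexylboranyl)hexadeca-7,10-dienoate (one regioisomer drawn; boron cis to the new hydrogen on each alkene) | C[C@H](O[Si](C)(C)C(C)(C)C)CCC/C(B(C1CCCCC1)C1CCCCC1)=C\C/C(B(C1CCCCC1)C1CCCCC1)=C\CCCCCC(=O)OC
F6 | step 7 | (S)-8-[(tert-butyldimethylsilyl)oxy]non-3-yn-1-ol | C[C@H](O[Si](C)(C)C(C)(C)C)CCCC#CCCO
F7 | step 7 | (S,Z)-8-[(tert-butyldimethylsilyl)oxy]non-3-en-1-ol | C[C@H](O[Si](C)(C)C(C)(C)C)CCC/C=C\CCO
F8 | step 7 | (S,Z)-tert-butyl[(9-iodonon-6-en-2-yl)oxy]dimethylsilane | C[C@H](O[Si](C)(C)C(C)(C)C)CCC/C=C\CCI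
F9 | step 7 | [(3Z,8S)-8-[(tert-butyldimethylsilyl)oxy]non-3-en-1-yl]triphenylphosphonium iodide | C[C@H](O[Si](C)(C)C(C)(C)C)CCC/C=C\CC[P+](c1ccccc1)(c1ccccc1)c1ccccc1.[I-]
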